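Locants: unprimed atoms belong to the N-linked indole, primed atoms to the N–H indole whose C3′ carries N1; prenyl = 3-methylbut-2-enyl.
Cuts: N1′–H is masked (SEM). The unprimed pyrrole ring is traced back to its C2 lactam and opened at C3–C3a. Then the N1–C2 (acetyl) bond, the N1–C3′ bond and the two aryl–CH2 prenyl bonds at C6 and C6′ are cut.
Enabling feature: C2–C3 of the unprimed indole is a bare two-carbon unit, and C3a sits next to C7a–N1 and para to the prenylated C6. C2–C3 can therefore arrive as an N-acetyl group and C3a as the C–Cl carbon of a 2-chloro-5-prenylaniline.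
Forward: the primed indole is bought as 6-bromoindole, then protected, prenylated and brominated at C3′. 5-Bromo-2-chloroaniline is prenylated, and the halves are joined at N1–C3′ and N-acetylated.
The only ring built, the unprimed five-membered ring, closes as an oxindole and is aromatised by hydride reduction and loss of water. SEM removal ends the route.
Stereochemistry: the target has no stereocentre and both alkenes end in CMe2, so nothing needs control. The hemiaminal carbon passed through late is racemic and vanishes.

Key step: step 7

Remark: 6-bromoindole, 5-bromo-2-chloroaniline and the prenylboronic ester are taken as purchased; SEM = 2-(trimethylsilyl)ethoxymethyl, IPent = 1,3-bis[2,6-di(pentan-3-yl)phenyl]imidazol-2-ylidene, dppf = 1,1′-bis(diphenylphosphino)ferrocene; the electron-rich compounds from the C3′ bromide onward are handled under argon.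

Step 1
Reactants: 1 6-bromo-1H-indole
Product: 2 6-bromo-1-SEM-indole
Conditions: NaH, DMF, 0 °C; SEMCl, 0 °C to rt
Reagents that add atoms: 2-(trimethylsilyl)ethoxymethyl chloride (SEMCl), C[Si](C)(C)CCOCCl
Why: N-Alkylation of the sodium indolide with the chloromethyl ether (SN2, standard SEM protection) masks N1′–H with a group that tolerates aqueous hydroxide, alkoxides, lithium amides, palladium catalysis and aluminium hydride and still leaves with fluoride at the end.

Step 2
Reactants: 2 6-bromo-1-SEM-indole; 3 3-methylbut-2-enylboronic acid pinacol ester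
Product: 4 6-prenyl-1-SEM-indole
Conditions: 3 (1.3 equiv), PdCl2(IPent)(3-chloropyridine) (2 mol %), 5 M aq KOH, THF, reflux
Reagents that add atoms: 3-methylbut-2-enylboronic acid pinacol ester 3, CC(C)=CCB1OC(C)(C)C(C)(C)O1
Why: Suzuki–Miyaura coupling of an aryl bromide with a 3,3-disubstituted allylboronate, in which the very bulky N-heterocyclic carbene ligand lets the allylpalladium intermediate relax to its primary sigma-bound form before reductive elimination, so that C6′ should be joined to the CH2 terminus (linear prenyl) and not to the tertiary carbon.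

Step 3
Reactants: 4 6-prenyl-1-SEM-indole
Product: 5 3-bromo-6-prenyl-1-SEM-indole
Conditions: NBS (1.0 equiv), THF, −78 to −20 °C, dark
Reagents that add atoms: N-bromosuccinimide (NBS), O=C1CCC(=O)N1Br
Why: Electrophilic aromatic bromination, relying on C3′ of an N-alkylindole being far more nucleophilic than a trisubstituted alkene, so one equivalent of NBS at low temperature in the dark should be consumed at C3′ before ionic addition or allylic bromination of the prenyl group can start.

Step 4
Reactants: 6 5-bromo-2-chloroaniline; 3 3-methylbut-2-enylboronic acid pinacol ester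
Product: 7 2-chloro-5-prenylaniline
Conditions: 3 (1.1 equiv), PdCl2(dppf) (3 mol %), K3PO4, THF/H2O, 65 °C
Reagents that add atoms: 3-methylbut-2-enylboronic acid pinacol ester 3, CC(C)=CCB1OC(C)(C)C(C)(C)O1
Why: Suzuki–Miyaura coupling that exploits the large rate gap between C–Br and the electron-rich C–Cl bond ortho to NH2 in oxidative addition to dppf-ligated zerovalent palladium, with the free amino group tolerated under aqueous phosphate conditions and the prenyl group transferred through its CH2 terminus.

Step 5
Reactants: 5 3-bromo-6-prenyl-1-SEM-indole; 7 2-chloro-5-prenylaniline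
Product: 8 N-(2-chloro-5-prenylphenyl)-6-prenyl-1-SEM-indol-3-amine
Conditions: Pd2(dba)3 (2.5 mol %), rac-BINAP (7.5 mol %), NaOt-Bu, toluene, 90 °C
Reagents that add atoms: none
Why: Buchwald–Hartwig amination in which BINAP-ligated zerovalent palladium adds to the C3′–Br bond but not to an aryl chloride at this temperature, so the primary aniline should be arylated once at nitrogen to form N1–C3′ while the chlorine that marks C3a and the C2′–H bond stay untouched.

Step 6
Reactants: 8 N-(2-chloro-5-prenylphenyl)-6-prenyl-1-SEM-indol-3-amine
Product: 9 N-(2-chloro-5-prenylphenyl)-N-(6-prenyl-1-SEM-indol-3-yl)acetamide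
Conditions: LiN(SiMe3)2 (1.05 equiv), THF, −78 °C; AcCl (1.2 equiv), −78 °C to rt
Reagents that add atoms: acetyl chloride, CC(=O)Cl
Why: N-Acylation of a preformed lithium diarylamide, chosen because the hindered, weakly nucleophilic diarylamine then reacts with acetyl chloride at low temperature and no HCl is released that could add to the prenyl double bonds.

Step 7
Reactants: 9 N-(2-chloro-5-prenylphenyl)-N-(6-prenyl-1-SEM-indol-3-yl)acetamide
Product: 10 6-prenyl-1-(6-prenyl-1-SEM-indol-3-yl)indolin-2-one
Conditions: NaOt-Bu (2.2 equiv), 1,4-dioxane, rt, 10 min; Pd(OAc)2 (5 mol %), PCy3 (10 mol %), 70 °C; aq NH4Cl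
Reagents that add atoms: none
Why: NaOt-Bu first turns the N,N-diaryl acetamide, whose alpha protons are acidified by the two aryl groups on nitrogen, into its sodium enolate; zerovalent palladium bearing the electron-rich, bulky PCy3 then inserts into the C–Cl bond at the future C3a, the tethered enolate replaces chloride on divalent palladium, and C–C reductive elimination from the carbon-bound six-membered azapalladacycle forges C3–C3a. The closest known reaction type is the palladium-catalysed intramolecular alpha-arylation of 2-haloanilide enolates to oxindoles, which is established for aryl chlorides with this catalyst and base combination. The single ring closed is the five-membered lactam, formally a 5-(enolendo)-exo closure that is unfavourable as a direct attack and becomes feasible because the bond is made by reductive elimination at the metal. No stereocentre arises, as C3 is a CH2 group. The step needs enolate arylation to win over C–H palladation at C2′ and needs the bond to form at one ortho position of the aniline ring only: the chlorine fixes that position in advance, the enolate is tethered, fully formed and a far better ligand for palladium than a C–H bond, and C2′ is shielded by the SEM group and by the twisted amide nitrogen. More than two equivalents of base are used because the oxindole is more acidic than the amide and rests as its enolate until the NH4Cl quench.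

Step 8
Reactants: 10 6-prenyl-1-(6-prenyl-1-SEM-indol-3-yl)indolin-2-one
Product: 12 6-prenyl-3-(6-prenylindol-1-yl)-1-SEM-indole, via 2-hydroxyindoline hemiaminal 11 (not isolated)
Conditions: i-Bu2AlH (2 equiv), CH2Cl2, −78 to 0 °C; aq potassium sodium tartrate; PPTS (cat.), CH2Cl2, rt
Reagents that add atoms: none
Why: Partial hydride reduction of a tertiary lactam followed by dehydration (the established oxindole-to-indole conversion): the tetrahedral aluminium hemiaminal persists at low temperature because the N-aryl nitrogen is a poor donor, hydrolysis gives the 2-hydroxyindoline, and trace acid expels water with gain of indole aromaticity, while trisubstituted alkenes and the SEM group are inert to i-Bu2AlH under these conditions.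

Step 9
Reactants: 12 6-prenyl-3-(6-prenylindol-1-yl)-1-SEM-indole
Product: 14 6-prenyl-3-(6-prenylindol-1-yl)-1H-indole, via N-hydroxymethyl bisindole 13 (not isolated)
Conditions: Bu4NF (1 M in THF, 5 equiv), THF, reflux
Reagents that add atoms: none
Why: Fluoride-induced SEM cleavage, in which attack at silicon triggers fragmentation to Me3SiF and ethene and the remaining N-hydroxymethyl indole expels formaldehyde under the basic conditions, a sequence that touches neither the prenyl groups nor the N1–C3′ bond.

Compound list
1 | 6-bromo-1H-indole | Brc1ccc2cc[nH]c2c1 | starting material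
2 | 6-bromo-1-{[2-(trimethylsilyl)ethoxy]methyl}indole | C[Si](C)(C)CCOCn1ccc2ccc(Br)cc21 | intermediate
3 | 3-methylbut-2-enylboronic acid pinacol ester | CC(C)=CCB1OC(C)(C)C(C)(C)O1 | starting material
4 | 6-(3-methylbut-2-enyl)-1-{[2-(trimethylsilyl)ethoxy]methyl}indole | CC(C)=CCc1ccc2ccn(COCC[Si](C)(C)C)c2c1 | intermediate
5 | 3-bromo-6-(3-methylbut-2-enyl)-1-{[2-(trimethylsilyl)ethoxy]methyl}indole | CC(C)=CCc1ccc2c(Br)cn(COCC[Si](C)(C)C)c2c1 | intermediate
6 | 5-bromo-2-chloroaniline | Nc1cc(Br)ccc1Cl | starting material
7 | 2-chloro-5-(3-methylbut-2-enyl)aniline | CC(C)=CCc1ccc(Cl)c(N)c1 | intermediate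
8 | N-[2-chloro-5-(3-methylbut-2-enyl)phenyl]-6-(3-methylbut-2-enyl)-1-{[2-(trimethylsilyl)ethoxy]methyl}indol-3-amine | CC(C)=CCc1ccc(Cl)c(Nc2cn(COCC[Si](C)(C)C)c3cc(CC=C(C)C)ccc23)c1 | intermediate
9 | N-[2-chloro-5-(3-methylbut-2-enyl)phenyl]-N-[6-(3-methylbut-2-enyl)-1-{[2-(trimethylsilyl)ethoxy]methyl}indol-3-yl]acetamide | CC(=O)N(c1cc(CC=C(C)C)ccc1Cl)c1cn(COCC[Si](C)(C)C)c2cc(CC=C(C)C)ccc12 | intermediate
10 | 6-(3-methylbut-2-enyl)-1-[6-(3-methylbut-2-enyl)-1-{[2-(trimethylsilyl)ethoxy]methyl}indol-3-yl]indolin-2-one | O=C1Cc2ccc(CC=C(C)C)cc2N1c1cn(COCC[Si](C)(C)C)c2cc(CC=C(C)C)ccc12 | intermediate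
11 | 6-(3-methylbut-2-enyl)-1-[6-(3-methylbut-2-enyl)-1-{[2-(trimethylsilyl)ethoxy]methyl}indol-3-yl]indolin-2-ol (racemic hemiaminal, not isolated) | OC1Cc2ccc(CC=C(C)C)cc2N1c1cn(COCC[Si](C)(C)C)c2cc(CC=C(C)C)ccc12 | intermediate
12 | 6-(3-methylbut-2-enyl)-3-[6-(3-methylbut-2-enyl)indol-1-yl]-1-{[2-(trimethylsilyl)ethoxy]methyl}indole | CC(C)=CCc1ccc2c(-n3ccc4ccc(CC=C(C)C)cc43)cn(COCC[Si](C)(C)C)c2c1 | intermediate
13 | {6-(3-methylbut-2-enyl)-3-[6-(3-methylbut-2-enyl)indol-1-yl]indol-1-yl}methanol (not isolated) | CC(C)=CCc1ccc2c(-n3ccc4ccc(CC=C(C)C)cc43)cn(CO)c2c1 | intermediate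
14 | 6-(3-methylbut-2-enyl)-3-[6-(3-methylbut-2-enyl)indol-1-yl]-1H-indole | CC(C)=CCc1ccc2c(-n3ccc4ccc(CC=C(C)C)cc43)c[nH]c2c1 | target

Total step count: 9.
Longest linear sequence: 8 steps (1 → 2 → 4 → 5 → 8 → 9 → 10 → 12 → 14). Step 4 is a one-step side branch that joins at step 5.

Steps most likely to fail

Step 7 (key step).
- What may go wrong:
  - Oxidative addition into the electron-rich C–Cl bond may be sluggish.
  - The arylpalladium intermediate may palladate C2′–H.
  - tert-Butoxide may attack the activated N,N-diaryl amide carbonyl and strip the acetyl group.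
  - The product enolate may be arylated by a second molecule.
- Fallback: ring closure on the assembled amide is given up and a ready-made lactam is attached instead. It sets out from 3 and 5.
- Commercial 6-bromoindolin-2-one F1 is coupled with 3 (PdCl2(dppf), K3PO4, dioxane/H2O, 80 °C) to give 6-(3-methylbut-2-enyl)indolin-2-one F2.
- F2 is then N-arylated with bromide 5 under Goldberg-type copper catalysis (CuI, trans-N,N′-dimethylcyclohexane-1,2-diamine, K2CO3, dioxane, 100 °C). These conditions are known to arylate oxindoles at nitrogen rather than at C3.
- The fallback comes back to the route at 10.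

Step 5.
- What may go wrong:
  - Oxidative addition into the electron-rich C3′–Br bond may be slow and accompanied by protodebromination.
  - The hindered, weakly nucleophilic ortho-chloroaniline may bind palladium poorly.
  - Palladium may insert prematurely into the C–Cl bond.
  - The electron-rich 3-aminoindole product may oxidise in air.
- Fallback: metal, nucleophile and bond order are all changed. It sets out from 4 and 7.
- Compound 4 is iodinated with N-iodosuccinimide (THF, −78 °C) to give 3-iodo-6-prenyl-1-SEM-indole F3.
- Compound 7 is acetylated with Ac2O (CH2Cl2, rt) to give N-(2-chloro-5-prenylphenyl)acetamide F4.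
- The two are joined by Goldberg amidation (CuI, N,N′-dimethylethylenediamine, K3PO4, toluene, 110 °C), which leaves aryl chlorides alone.
- This bypasses 8 and step 6 and comes back to the route at 9.

Step 4.
- What may go wrong:
  - Allylic transposition on palladium may form the C–C bond at the tertiary prenyl terminus.
  - Partial insertion into C–Cl may occur.
  - The bromoaniline may self-condense by N-arylation.
- Fallback: the regiochemical question is removed. It sets out from 6.
- Suzuki–Miyaura coupling with allylboronic acid pinacol ester, whose two termini are equivalent (PdCl2(dppf), K3PO4, THF/H2O, 65 °C), should give 5-allyl-2-chloroaniline F5.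
- Olefin cross-metathesis with excess 2-methylbut-2-ene then converts allyl into prenyl. The catalyst is second-generation Grubbs catalyst RuCl2(=CHPh)(PCy3)(SIMes), SIMes = 1,3-dimesitylimidazolidin-2-ylidene, in CH2Cl2 at 40 °C.
- The fallback comes back to the route at 7.

Further compounds
F1 | step 7 | 6-bromoindolin-2-one (purchased) | O=C1Cc2ccc(Br)cc2N1
F2 | step 7 | 6-(3-methylbut-2-enyl)indolin-2-one | CC(C)=CCc1ccc2c(c1)NC(=O)C2
F3 | step 5 | 3-iodo-6-(3-methylbut-2-enyl)-1-{[2-(trimethylsilyl)ethoxy]methyl}indole | CC(C)=CCc1ccc2c(I)cn(COCC[Si](C)(C)C)c2c1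
F4 | step 5 | N-[2-chloro-5-(3-methylbut-2-enyl)phenyl]acetamide | CC(=O)Nc1cc(CC=C(C)C)ccc1Cl
F5 | step 4 | 5-allyl-2-chloroaniline | C=CCc1ccc(Cl)c(N)c1
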